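**Retrosynthetic overview**
1. Target 22 ⇐ global O-demethylation of pentaphenol hexadecamethyl ether 21 ⇐ fivefold Dakin oxidation of octamer pentaaldehyde 19.
2. Feature (rings lettered A to H along the chain, ring atoms numbered as in the target SMILES): rings B, C, E, G and H each carry a C4 hydroxyl para to the C1 ether carbon, so C4 can first be a formyl group that activates a C1 fluoride for SNAr and afterwards become the hydroxyl.
3. 19 ⇐ SNAr of A–B phenol 18 on hexamer fluoride 13; 13 ⇐ two iterations of dimer phenol 8 (rings E–F, then rings C–D) onto the G–H dialdehyde 9, each followed by acetal hydrolysis that switches the next fluoride on.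
4. 8 and 9 both come from dimer 6 (Dakin oxidation of the ring that becomes D or F, or acetal hydrolysis); the C6 oxygen of rings C, E and G is installed by ortho-lithiation, borylation and oxidation next to fluorine.
5. No ring is formed: seven rings are bought as 4-fluoro-2,6-dimethoxybenzaldehyde and ring A as 2,4,6-trimethoxybenzaldehyde; they are joined in the order G–H, E–F, C–D, then A–B.

Key step: step 14

Remark: the target has no stereocentre; a dioxolane in place of a formyl group is taken to switch the para fluoride off for SNAr, and its hydrolysis to switch it on again, so no phenol protecting group is needed.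

Step 1
Reactants: 1 4-fluoro-2,6-dimethoxybenzaldehyde
Product: 2 2-(4-fluoro-2,6-dimethoxyphenyl)-1,3-dioxolane
Conditions: ethylene glycol, p-TsOH (cat.), toluene, reflux (Dean–Stark); Et3N quench
Reagents that add atoms: ethylene glycol OCCO
Why: Acid-catalysed acetalisation driven by azeotropic removal of water; the dioxolane tolerates the organolithium of step 2 and removes the para activation of the fluoride.

Step 2
Reactants: 2 2-(4-fluoro-2,6-dimethoxyphenyl)-1,3-dioxolane
Product: 5 3-(1,3-dioxolan-2-yl)-6-fluoro-2,4-dimethoxyphenol, via aryllithium 3 (not isolated), via lithium aryltrimethoxyborate 4 (not isolated)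
Conditions: n-BuLi, THF, −78 °C; B(OMe)3, −78 to 0 °C; 30% H2O2, 0 °C to rt
Reagents that add atoms: hydrogen peroxide OO
Why: Directed ortho-metalation at the only ring hydrogens, which are equivalent and lie between fluorine and methoxy, followed by borylation and oxidative aryl shift from boron to oxygen; at −78 °C the 2-fluoroaryllithium should not lose LiF and ring lithiation should outrun attack on the acetal.

Step 3
Reactants: 5 3-(1,3-dioxolan-2-yl)-6-fluoro-2,4-dimethoxyphenol; 1 4-fluoro-2,6-dimethoxybenzaldehyde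
Product: 6 4-[3-(1,3-dioxolan-2-yl)-6-fluoro-2,4-dimethoxyphenoxy]-2,6-dimethoxybenzaldehyde
Conditions: K2CO3, DMF, 90 °C
Reagents that add atoms: none
Why: SNAr (addition–elimination) of the phenoxide of 5 on the fluoride para to the formyl group of 1; the fluoride of 5 has only an acetal para to it and a phenoxide ortho to it, so self-condensation should not occur.

Step 4
Reactants: 6 4-[3-(1,3-dioxolan-2-yl)-6-fluoro-2,4-dimethoxyphenoxy]-2,6-dimethoxybenzaldehyde
Product: 8 4-[3-(1,3-dioxolan-2-yl)-6-fluoro-2,4-dimethoxyphenoxy]-2,6-dimethoxyphenol, via aryl formate 7 (not isolated)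
Conditions: mCPBA, NaHCO3, CH2Cl2, 0 °C to rt; then K2CO3 (cat.), MeOH, rt
Reagents that add atoms: mCPBA OOC(=O)c1cccc(Cl)c1
Why: Dakin-type Baeyer–Villiger oxidation in which the aryl group with two ortho methoxy groups and a para aryloxy group migrates in preference to hydride, then base-catalysed methanolysis of the formate; the bicarbonate buffer should keep the acid-labile dioxolane intact.

Step 5
Reactants: 6 4-[3-(1,3-dioxolan-2-yl)-6-fluoro-2,4-dimethoxyphenoxy]-2,6-dimethoxybenzaldehyde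
Product: 9 4-fluoro-3-(4-formyl-3,5-dimethoxyphenoxy)-2,6-dimethoxybenzaldehyde (rings G–H)
Conditions: PPTS, acetone/H2O, 40 °C
Reagents that add atoms: water O
Why: Acid-catalysed acetal hydrolysis through the aryl-stabilised oxocarbenium ion restores the formyl group and thereby switches on the fluoride para to it.

Step 6
Reactants: 8 dimer phenol (here rings E–F); 9 G–H dialdehyde
Product: 10 tetramer E–H acetal (the phenol oxygen of 8 bonded to the former C–F carbon of 9; ring E: C1 fluorine, C4 dioxolane; C4 formyl on rings G and H)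
Conditions: Cs2CO3, DMSO, 90 °C, argon
Reagents that add atoms: none
Why: SNAr of the 2,6-dimethoxyphenoxide of 8 on the ring G fluoride of 9, para to the ring G formyl group; the fluoride of 8 stays inert because its ring carries the dioxolane, so the coupling cannot run on to oligomers.

Step 7
Reactants: 10 tetramer E–H acetal
Product: 11 tetramer E–H trialdehyde fluoride (ring E: C1 fluorine, C4 formyl)
Conditions: PPTS, acetone/H2O, 40 °C
Reagents that add atoms: water O
Why: Mild acetal hydrolysis unmasks the ring E formyl group and arms the ring E fluoride; diaryl ethers, methyl ethers and the other formyl groups are inert to PPTS.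

Step 8
Reactants: 8 dimer phenol (here rings C–D); 11 tetramer E–H trialdehyde fluoride
Product: 12 hexamer C–H acetal (the phenol oxygen of 8 bonded to ring E C1 of 11 in place of fluorine; ring C: C1 fluorine, C4 dioxolane; C4 formyl on rings E, G and H)
Conditions: Cs2CO3, DMSO, 100 °C, argon
Reagents that add atoms: none
Why: The same SNAr as in step 6, now joining the ring D oxygen to C1 of ring E at the fluoride para to the ring E formyl group.

Step 9
Reactants: 12 hexamer C–H acetal
Product: 13 hexamer C–H tetraaldehyde fluoride (ring C: C1 fluorine, C4 formyl)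
Conditions: PPTS, acetone/H2O, 40 °C
Reagents that add atoms: water O
Why: Acetal hydrolysis as in step 7 frees the ring C formyl group and activates the last fluoride.

Step 10
Reactants: 14 2,4,6-trimethoxybenzaldehyde
Product: 16 2,4,6-trimethoxyphenol, via 2,4,6-trimethoxyphenyl formate 15 (not isolated)
Conditions: mCPBA, CH2Cl2, 0 °C to rt; then K2CO3 (cat.), MeOH, rt
Reagents that add atoms: mCPBA OOC(=O)c1cccc(Cl)c1
Why: Dakin-type Baeyer–Villiger oxidation of a 2,4,6-trialkoxybenzaldehyde with aryl migration, then formate methanolysis; it also serves as a small model of the key step.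

Step 11
Reactants: 16 2,4,6-trimethoxyphenol; 1 4-fluoro-2,6-dimethoxybenzaldehyde
Product: 17 2,6-dimethoxy-4-(2,4,6-trimethoxyphenoxy)benzaldehyde (rings A–B)
Conditions: K2CO3, DMF, 100 °C
Reagents that add atoms: none
Why: SNAr of the electron-rich phenoxide at the fluoride para to formyl; the product has neither phenol nor fluoride, so only one coupling can occur.

Step 12
Reactants: 17 2,6-dimethoxy-4-(2,4,6-trimethoxyphenoxy)benzaldehyde
Product: 18 2-hydroxy-6-methoxy-4-(2,4,6-trimethoxyphenoxy)benzaldehyde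
Conditions: BCl3, CH2Cl2, −78 to 0 °C; aqueous work-up
Reagents that add atoms: none
Why: Chelation-controlled mono-O-demethylation: BCl3 bound to the formyl oxygen cleaves one of the two equivalent ortho methoxy groups, and the resulting boron chelate resists a second cleavage; the ring A methoxy groups have no neighbouring carbonyl and should survive at low temperature.

Step 13
Reactants: 18 A–B phenol; 13 hexamer C–H tetraaldehyde fluoride
Product: 19 octamer pentaaldehyde (hexadecamethyl ether; C4 formyl on rings B, C, E, G and H)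
Conditions: Cs2CO3, DMSO, 100 °C, argon
Reagents that add atoms: none
Why: SNAr of the phenoxide of 18 (ring B C5 oxygen) on the ring C fluoride of 13, para to the ring C formyl group; 18 has no fluoride and 13 no phenol, so a single ether bond completes the eight-ring chain.

Step 14
Reactants: 19 octamer pentaaldehyde
Product: 21 octamer pentaphenol hexadecamethyl ether, via octamer pentaformate 20 (not isolated)
Conditions: mCPBA (7.5 equiv), CH2Cl2, 0 °C to rt; then K2CO3 (cat.), degassed MeOH, 0 °C, argon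
Reagents that add atoms: mCPBA OOC(=O)c1cccc(Cl)c1
Why: Dakin-type Baeyer–Villiger oxidation run five times on one substrate: the peracid adds to each formyl carbon to give a Criegee adduct, from which the aryl group migrates to oxygen with loss of 3-chlorobenzoate, giving five aryl formates (five new aryl C4–O bonds on rings B, C, E, G and H) that catalytic K2CO3 in methanol cleaves to the phenols. The closest known reaction is the peracid oxidation of 2,4,6-trialkoxybenzaldehydes to phenols, used on the same ring type in steps 4 and 10. No ring is closed and no stereocentre is formed. The step needs aryl over hydride migration at every formyl group, which the two ortho oxygens and the para oxygen of each migrating ring should secure by stabilising the electron-deficient migrating carbon. It also needs the oxidant to spare the formyl-free rings A, D and F and the new oxygens: the peracid is held to a small excess per formyl group at low temperature, the new oxygens stay masked as formates while oxidant is present, and the remaining peracid is removed in the work-up before methanolysis under argon.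

Step 15
Reactants: 21 octamer pentaphenol hexadecamethyl ether
Product: 22 CNP0175816.0 (target, twenty-one free hydroxyls)
Conditions: BBr3 (excess), CH2Cl2, −78 °C to rt; H2O quench; Sephadex LH-20 under argon
Reagents that add atoms: none
Why: Lewis-acid ether cleavage in which each ArO–Me oxygen binds BBr3 and bromide attacks the methyl carbon (SN2), while diaryl ether bonds are not cleaved; aqueous quench should free all twenty-one hydroxyls.

**Compound list**
1 | 4-fluoro-2,6-dimethoxybenzaldehyde | COc1cc(F)cc(OC)c1C=O | starting material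
2 | 2-(4-fluoro-2,6-dimethoxyphenyl)-1,3-dioxolane | COc1cc(F)cc(OC)c1C1OCCO1 | intermediate
3 | [3-(1,3-dioxolan-2-yl)-6-fluoro-2,4-dimethoxyphenyl]lithium | COc1cc(F)c([Li])c(OC)c1C1OCCO1 | intermediate (not isolated)
4 | lithium [3-(1,3-dioxolan-2-yl)-6-fluoro-2,4-dimethoxyphenyl]trimethoxyborate | [Li+].CO[B-](OC)(OC)c1c(F)cc(OC)c(C2OCCO2)c1OC | intermediate (not isolated)
5 | 3-(1,3-dioxolan-2-yl)-6-fluoro-2,4-dimethoxyphenol | COc1cc(F)c(O)c(OC)c1C1OCCO1 | intermediate
6 | 4-[3-(1,3-dioxolan-2-yl)-6-fluoro-2,4-dimethoxyphenoxy]-2,6-dimethoxybenzaldehyde | COc1cc(F)c(Oc2cc(OC)c(C=O)c(OC)c2)c(OC)c1C1OCCO1 | intermediate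
7 | 4-[3-(1,3-dioxolan-2-yl)-6-fluoro-2,4-dimethoxyphenoxy]-2,6-dimethoxyphenyl formate | COc1cc(F)c(Oc2cc(OC)c(OC=O)c(OC)c2)c(OC)c1C1OCCO1 | intermediate (not isolated)
8 | 4-[3-(1,3-dioxolan-2-yl)-6-fluoro-2,4-dimethoxyphenoxy]-2,6-dimethoxyphenol (dimer phenol) | COc1cc(F)c(Oc2cc(OC)c(O)c(OC)c2)c(OC)c1C1OCCO1 | intermediate
9 | 4-fluoro-3-(4-formyl-3,5-dimethoxyphenoxy)-2,6-dimethoxybenzaldehyde (G–H dialdehyde) | COc1cc(F)c(Oc2cc(OC)c(C=O)c(OC)c2)c(OC)c1C=O | intermediate
10 | tetramer E–H acetal | COc1cc(F)c(Oc2cc(OC)c(Oc3cc(OC)c(C=O)c(OC)c3Oc3cc(OC)c(C=O)c(OC)c3)c(OC)c2)c(OC)c1C1OCCO1 | intermediate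
11 | tetramer E–H trialdehyde fluoride | COc1cc(F)c(Oc2cc(OC)c(Oc3cc(OC)c(C=O)c(OC)c3Oc3cc(OC)c(C=O)c(OC)c3)c(OC)c2)c(OC)c1C=O | intermediate
12 | hexamer C–H acetal | COc1cc(F)c(Oc2cc(OC)c(Oc3cc(OC)c(C=O)c(OC)c3Oc3cc(OC)c(Oc4cc(OC)c(C=O)c(OC)c4Oc4cc(OC)c(C=O)c(OC)c4)c(OC)c3)c(OC)c2)c(OC)c1C1OCCO1 | intermediate
13 | hexamer C–H tetraaldehyde fluoride | COc1cc(F)c(Oc2cc(OC)c(Oc3cc(OC)c(C=O)c(OC)c3Oc3cc(OC)c(Oc4cc(OC)c(C=O)c(OC)c4Oc4cc(OC)c(C=O)c(OC)c4)c(OC)c3)c(OC)c2)c(OC)c1C=O | intermediate
14 | 2,4,6-trimethoxybenzaldehyde | COc1cc(OC)c(C=O)c(OC)c1 | starting material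
15 | 2,4,6-trimethoxyphenyl formate | COc1cc(OC)c(OC=O)c(OC)c1 | intermediate (not isolated)
16 | 2,4,6-trimethoxyphenol | COc1cc(OC)c(O)c(OC)c1 | intermediate
17 | 2,6-dimethoxy-4-(2,4,6-trimethoxyphenoxy)benzaldehyde | COc1cc(OC)c(Oc2cc(OC)c(C=O)c(OC)c2)c(OC)c1 | intermediate
18 | 2-hydroxy-6-methoxy-4-(2,4,6-trimethoxyphenoxy)benzaldehyde | COc1cc(OC)c(Oc2cc(OC)c(C=O)c(O)c2)c(OC)c1 | intermediate
19 | octamer pentaaldehyde | COc1cc(OC)c(Oc2cc(OC)c(C=O)c(Oc3cc(OC)c(C=O)c(OC)c3Oc3cc(OC)c(Oc4cc(OC)c(C=O)c(OC)c4Oc4cc(OC)c(Oc5cc(OC)c(C=O)c(OC)c5Oc5cc(OC)c(C=O)c(OC)c5)c(OC)c4)c(OC)c3)c2)c(OC)c1 | intermediate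
20 | octamer pentaformate | COc1cc(OC)c(Oc2cc(OC)c(OC=O)c(Oc3cc(OC)c(OC=O)c(OC)c3Oc3cc(OC)c(Oc4cc(OC)c(OC=O)c(OC)c4Oc4cc(OC)c(Oc5cc(OC)c(OC=O)c(OC)c5Oc5cc(OC)c(OC=O)c(OC)c5)c(OC)c4)c(OC)c3)c2)c(OC)c1 | intermediate (not isolated)
21 | octamer pentaphenol hexadecamethyl ether | COc1cc(OC)c(Oc2cc(OC)c(O)c(Oc3cc(OC)c(O)c(OC)c3Oc3cc(OC)c(Oc4cc(OC)c(O)c(OC)c4Oc4cc(OC)c(Oc5cc(OC)c(O)c(OC)c5Oc5cc(OC)c(O)c(OC)c5)c(OC)c4)c(OC)c3)c2)c(OC)c1 | intermediate
22 | CNP0175816.0 | Oc1cc(O)c(Oc2cc(O)c(O)c(Oc3cc(O)c(O)c(O)c3Oc3cc(O)c(Oc4cc(O)c(O)c(O)c4Oc4cc(O)c(Oc5cc(O)c(O)c(O)c5Oc5cc(O)c(O)c(O)c5)c(O)c4)c(O)c3)c2)c(O)c1 | target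

**Totals**
Total step count: 15.
Longest linear sequence: 11 steps (steps 1, 2, 3, 4, 6, 7, 8, 9, 13, 14, 15).

**Steps most likely to fail**

Step 13. The fluoride displacement may stall, because the phenoxide of 18 is conjugated with its ortho formyl group and the ring C fluoride is crowded by an ortho aryloxy group. At the temperature then needed, ether exchange at other aryloxy carbons para to formyl may compete. Fallback: set out from 18 and mask its formyl group (ethylene glycol, p-TsOH cat., toluene, Dean–Stark) to give 2-(1,3-dioxolan-2-yl)-3-methoxy-5-(2,4,6-trimethoxyphenoxy)phenol F1, whose phenoxide is an ordinary electron-rich nucleophile. SNAr of F1 on 13 (Cs2CO3, DMSO) should give the octamer tetraaldehyde ring B dioxolane F2. Hydrolysis (PPTS, acetone/H2O) comes back to the route at 19.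

Step 14. Oxidation of all five formyl groups may be incomplete, hydride migration may give carboxylic acids at a late formyl group, and the peracid may attack the formyl-free rings A, D and F. Fallback: stage the oxidation as three plus two, setting out from 12. Threefold Dakin oxidation of 12 (mCPBA, NaHCO3, CH2Cl2) should give the hexamer triformate acetal F3, which is methanolysed (K2CO3 cat., MeOH) to the hexamer triphenol acetal F4. MeI and K2CO3 in acetone cap the three phenols as the hexamer tri-O-methyl acetal F5, and PPTS in acetone/H2O then gives the hexamer monoaldehyde fluoride F6. SNAr of 18 on F6 (Cs2CO3, DMSO) gives the octamer dialdehyde nonadecamethyl ether F7. Twofold Dakin oxidation through the octamer diformate nonadecamethyl ether F8 gives the octamer diphenol nonadecamethyl ether F9. BBr3 as in step 15 cleaves all nineteen methyl ethers, and the route comes back at 22.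

Step 15. Some of the sixteen methyl ethers may resist cleavage, and the pyrogallol-type rings may oxidise in air during isolation of the free polyphenol. Fallback: set out from 21, treat with BBr3 as before and acetylate the crude product without purification (Ac2O, pyridine, DMAP cat.) to the henicosaacetate of the target F10. F10 should be stable to air and can be purified on silica, with under-demethylated fractions returned to BBr3. Acid methanolysis (HCl in MeOH, argon) then comes back to the route at 22.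

Further compounds
F1 | step 13 | 2-(1,3-dioxolan-2-yl)-3-methoxy-5-(2,4,6-trimethoxyphenoxy)phenol | COc1cc(OC)c(Oc2cc(OC)c(C3OCCO3)c(O)c2)c(OC)c1
F2 | step 13 | octamer tetraaldehyde ring B dioxolane | COc1cc(OC)c(Oc2cc(OC)c(C3OCCO3)c(Oc3cc(OC)c(C=O)c(OC)c3Oc3cc(OC)c(Oc4cc(OC)c(C=O)c(OC)c4Oc4cc(OC)c(Oc5cc(OC)c(C=O)c(OC)c5Oc5cc(OC)c(C=O)c(OC)c5)c(OC)c4)c(OC)c3)c2)c(OC)c1
F3 | step 14 | hexamer triformate acetal | COc1cc(F)c(Oc2cc(OC)c(Oc3cc(OC)c(OC=O)c(OC)c3Oc3cc(OC)c(Oc4cc(OC)c(OC=O)c(OC)c4Oc4cc(OC)c(OC=O)c(OC)c4)c(OC)c3)c(OC)c2)c(OC)c1C1OCCO1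
F4 | step 14 | hexamer triphenol acetal | COc1cc(F)c(Oc2cc(OC)c(Oc3cc(OC)c(O)c(OC)c3Oc3cc(OC)c(Oc4cc(OC)c(O)c(OC)c4Oc4cc(OC)c(O)c(OC)c4)c(OC)c3)c(OC)c2)c(OC)c1C1OCCO1
F5 | step 14 | hexamer tri-O-methyl acetal | COc1cc(F)c(Oc2cc(OC)c(Oc3cc(OC)c(OC)c(OC)c3Oc3cc(OC)c(Oc4cc(OC)c(OC)c(OC)c4Oc4cc(OC)c(OC)c(OC)c4)c(OC)c3)c(OC)c2)c(OC)c1C1OCCO1
F6 | step 14 | hexamer monoaldehyde fluoride | COc1cc(F)c(Oc2cc(OC)c(Oc3cc(OC)c(OC)c(OC)c3Oc3cc(OC)c(Oc4cc(OC)c(OC)c(OC)c4Oc4cc(OC)c(OC)c(OC)c4)c(OC)c3)c(OC)c2)c(OC)c1C=O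
F7 | step 14 | octamer dialdehyde nonadecamethyl ether | COc1cc(OC)c(Oc2cc(OC)c(C=O)c(Oc3cc(OC)c(C=O)c(OC)c3Oc3cc(OC)c(Oc4cc(OC)c(OC)c(OC)c4Oc4cc(OC)c(Oc5cc(OC)c(OC)c(OC)c5Oc5cc(OC)c(OC)c(OC)c5)c(OC)c4)c(OC)c3)c2)c(OC)c1
F8 | step 14 | octamer diformate nonadecamethyl ether | COc1cc(OC)c(Oc2cc(OC)c(OC=O)c(Oc3cc(OC)c(OC=O)c(OC)c3Oc3cc(OC)c(Oc4cc(OC)c(OC)c(OC)c4Oc4cc(OC)c(Oc5cc(OC)c(OC)c(OC)c5Oc5cc(OC)c(OC)c(OC)c5)c(OC)c4)c(OC)c3)c2)c(OC)c1
F9 | step 14 | octamer diphenol nonadecamethyl ether | COc1cc(OC)c(Oc2cc(OC)c(O)c(Oc3cc(OC)c(O)c(OC)c3Oc3cc(OC)c(Oc4cc(OC)c(OC)c(OC)c4Oc4cc(OC)c(Oc5cc(OC)c(OC)c(OC)c5Oc5cc(OC)c(OC)c(OC)c5)c(OC)c4)c(OC)c3)c2)c(OC)c1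
F10 | step 15 | henicosaacetate of the target | CC(=O)Oc1cc(OC(C)=O)c(Oc2cc(OC(C)=O)c(OC(C)=O)c(Oc3cc(OC(C)=O)c(OC(C)=O)c(OC(C)=O)c3Oc3cc(OC(C)=O)c(Oc4cc(OC(C)=O)c(OC(C)=O)c(OC(C)=O)c4Oc4cc(OC(C)=O)c(Oc5cc(OC(C)=O)c(OC(C)=O)c(OC(C)=O)c5Oc5cc(OC(C)=O)c(OC(C)=O)c(OC(C)=O)c5)c(OC(C)=O)c4)c(OC(C)=O)c3)c2)c(OC(C)=O)c1
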